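**Retrosynthetic overview**
- The strategy rests on the C1–C8a bond. C1 is the quinone carbonyl carbon of ring B next to the side-chain-bearing C2, and C8a is the fusion carbon of the 5,8-dioxygenated ring A. C1 corresponds to the oxidised branch-methyl carbon of a geranylhydroquinone chain.
- Target 26 ⇒ shikonin 20 + (3Z)-5-methylhexa-3,5-dienoic acid 24 (ester bond at C1'–O; 24 from methacrolein by a Z-selective Wittig reaction).
- 20 ⇒ 5,8-dimethoxy-1-naphthol 17 (oxidation at C4, cleavage of the two peri methyl ethers, desilylation). Ring A is bought; ring B is the only ring formed.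
- Ring B of 17 (C1–C2–C3–C4–C4a–C8a) ⇒ Z acid 14 by opening C1–C8a (intramolecular acylation of ring A at its one free ortho carbon).
- 14 ⇒ Z iodide 13 ⇒ proximal Z stannane 11 from (R)-propargylic alcohol 10 (hydroxyl-directed trans-hydrostannation; C1' set by asymmetric transfer hydrogenation of ynone 9) ⇒ arylpropyne 4 + Weinreb amide 7.

Key step: step 9

Remark: C1' is R (shikonin series) and keeps this descriptor from 10 to 26, since the ring-side carbon outranks the side-chain CH2 at every stage and no bond to C1' is broken after step 4; 1, 2, 5, 21 and 22 are taken as purchased, and naphthazarins 19, 20 and 26 are drawn as one of their two rapidly equilibrating tautomers.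

**Route**

Step 1
Reactants: 1 2-bromo-1,4-dimethoxybenzene; 2 methoxyallene
Product: 4 3-(2,5-dimethoxyphenyl)prop-1-yne, via Grignard reagent 3 (not isolated)
Conditions: Mg, THF, reflux; then 2 (1.1 equiv), CuBr (5 mol %), THF/Et2O, –10 °C → rt; aq NH4Cl
Reagents that add atoms: none
Why: Copper-catalysed SN2' substitution of the allenyl ether by the aryl Grignard reagent puts the aryl group on the CH2 terminus and expels methoxide, which should give the propargyl arene free of the arylallene that arylmetal/propargyl bromide couplings produce.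

Step 2
Reactants: 5 4-methylpent-3-enoic acid
Product: 7 N-methoxy-N,4-dimethylpent-3-enamide, via acyl imidazole 6 (not isolated)
Conditions: CDI (1.1 equiv), CH2Cl2, rt; then MeNH(OMe)·HCl (1.2 equiv), rt
Reagents that add atoms: N,O-dimethylhydroxylamine hydrochloride, CNOC.Cl
Why: Weinreb amide formation through the acyl imidazole needs no strong base, so the β,γ double bond should stay out of conjugation.

Step 3
Reactants: 4 3-(2,5-dimethoxyphenyl)prop-1-yne; 7 N-methoxy-N,4-dimethylpent-3-enamide
Product: 9 1-(2,5-dimethoxyphenyl)-7-methyloct-6-en-2-yn-4-one, via lithium acetylide 8 (not isolated)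
Conditions: 4, n-BuLi (1.0 equiv), THF, –78 °C; then 7, –78 → –20 °C; inverse quench into cold aq NaH2PO4
Reagents that add atoms: none
Why: Kinetic deprotonation of the terminal alkyne and acyl substitution on the Weinreb amide, which stops at the ketone stage until the cold, weakly acidic quench, should give the ynone without amine bases that would isomerise it to an allenyl ketone.

Step 4
Reactants: 9 1-(2,5-dimethoxyphenyl)-7-methyloct-6-en-2-yn-4-one
Product: 10 (4R)-1-(2,5-dimethoxyphenyl)-7-methyloct-6-en-2-yn-4-ol
Conditions: Ru[(R,R)-TsNCH(Ph)CH(Ph)NH](p-cymene) (2 mol %, preformed from RuCl[(R,R)-TsNCH(Ph)CH(Ph)NH2](p-cymene) and KOH), i-PrOH, rt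
Reagents that add atoms: none
Why: Noyori asymmetric transfer hydrogenation, in which the alkynyl group takes the place an aryl group takes with aryl ketones in the six-membered Ru–H/N–H transition state, so the (R,R) catalyst is expected to give the (R)-carbinol that becomes C1' of the target, and the base-free amido complex avoids propargyl–allenyl isomerisation.

Step 5
Reactants: 10 (4R)-1-(2,5-dimethoxyphenyl)-7-methyloct-6-en-2-yn-4-ol
Product: 11 (2Z,4R)-1-(2,5-dimethoxyphenyl)-7-methyl-3-(tributylstannyl)octa-2,6-dien-4-ol
Conditions: [Cp*RuCl]4 (2 mol %), Bu3SnH (1.1 equiv), CH2Cl2, rt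
Reagents that add atoms: tributyltin hydride, CCCC[SnH](CCCC)CCCC
Why: Hydroxyl-directed ruthenium-catalysed trans-hydrostannation, in which hydrogen bonding of the free OH to the chloride ligand steers tin to the alkyne carbon next to the carbinol and H adds anti, so tin and the arylmethyl group end up cis as the ring closure requires, whereas a hydroxyl-directed hydroalumination would place the metal on the distal carbon.

Step 6
Reactants: 11 (2Z,4R)-1-(2,5-dimethoxyphenyl)-7-methyl-3-(tributylstannyl)octa-2,6-dien-4-ol
Product: 12 tert-butyl{[(2Z,4R)-1-(2,5-dimethoxyphenyl)-7-methyl-3-(tributylstannyl)octa-2,6-dien-4-yl]oxy}dimethylsilane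
Conditions: TBSOTf (1.3 equiv), 2,6-lutidine (2.5 equiv), CH2Cl2, –78 → 0 °C
Reagents that add atoms: tert-butyldimethylsilyl trifluoromethanesulfonate, CC(C)(C)[Si](C)(C)OS(=O)(=O)C(F)(F)F
Why: Silylation with a silyl triflate and a hindered base masks the hydroxyl, so that the next step cannot divert into 5-endo iodoetherification onto the prenyl alkene and C1' stays protected through ring closure, oxidation and demethylation.

Step 7
Reactants: 12 tert-butyl{[(2Z,4R)-1-(2,5-dimethoxyphenyl)-7-methyl-3-(tributylstannyl)octa-2,6-dien-4-yl]oxy}dimethylsilane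
Product: 13 tert-butyl{[(2Z,4R)-1-(2,5-dimethoxyphenyl)-3-iodo-7-methylocta-2,6-dien-4-yl]oxy}dimethylsilane
Conditions: I2 (1.05 equiv), CH2Cl2, –78 → 0 °C; aq Na2S2O3
Reagents that add atoms: iodine, II
Why: Iododestannylation by ipso attack of iodine on the C–Sn bond proceeds with retention of alkene geometry and should be far faster than any reaction of iodine with the trisubstituted alkene or the arene.

Step 8
Reactants: 13 tert-butyl{[(2Z,4R)-1-(2,5-dimethoxyphenyl)-3-iodo-7-methylocta-2,6-dien-4-yl]oxy}dimethylsilane
Product: 14 (Z)-2-[(1R)-1-(tert-butyldimethylsilyloxy)-4-methylpent-3-enyl]-4-(2,5-dimethoxyphenyl)but-2-enoic acid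
Conditions: Pd(OAc)2 (5 mol %), dppf (10 mol %), CO (1 atm), KOAc (4 equiv), DMF/H2O 10:1, 60 °C; work-up at pH 4
Reagents that add atoms: carbon monoxide, [C-]#[O+]; water, O
Why: Palladium-catalysed hydroxycarbonylation (oxidative addition into C–I, CO insertion, capture of the acyl group by acetate/water) retains the alkene geometry and gives the acid directly, so no ester hydrolysis is needed that could scramble the Z alkene.

Step 9
Reactants: 14 (Z)-2-[(1R)-1-(tert-butyldimethylsilyloxy)-4-methylpent-3-enyl]-4-(2,5-dimethoxyphenyl)but-2-enoic acid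
Product: 17 2-[(1R)-1-(tert-butyldimethylsilyloxy)-4-methylpent-3-enyl]-5,8-dimethoxynaphthalen-1-ol, via acyl trifluoroacetate 15 (not isolated), via 4H-naphthalen-1-one tautomer 16 (not isolated)
Conditions: TFAA (1.2 equiv), 2,6-di-tert-butylpyridine (3 equiv), CH2Cl2 (0.02 M), –20 °C → rt; aq NaHCO3
Reagents that add atoms: none
Why: TFAA turns the acid into mixed anhydride 15, and since the alkene is Z, with the carboxyl on the same side as the arylmethyl group, the activated carbonyl carbon lies within bonding distance of C6 of the dimethoxyphenyl ring (its only unsubstituted ortho carbon, itself ortho to a methoxy group), which attacks it; trifluoroacetate leaves and the arenium ion gives its proton to the hindered pyridine. This is an intramolecular Friedel–Crafts acylation through a mixed anhydride, the ring-closing stage of the Stobbe route to naphthols and of the cyclodehydration of 4-arylbutenoic acids to 1-naphthols. Ring B (C1–C2–C3–C4–C4a–C8a) closes in a 6-exo-trig mode with formation of C1–C8a, and dienone 16 should enolise at once to naphthol 17 because that restores a naphthalene. No stereocentre is formed, and C1' cannot ionise, since before closure it is flanked by the electron-poor acyl-substituted alkene carbon and the medium stays buffered throughout. The step needs (a) the Z geometry to persist, which the pyridine base secures by trapping CF3CO2H while being too hindered to form an acylpyridinium ion and too weak to deprotonate C4 to a vinylketene, and (b) attack by the arene and not by the trisubstituted side-chain alkene, which the cis alkene secures by preorganising the arene for six-membered closure, whereas the side-chain alkene would have to close a five-membered ring through a freely rotating chain.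

Step 10
Reactants: 17 2-[(1R)-1-(tert-butyldimethylsilyloxy)-4-methylpent-3-enyl]-5,8-dimethoxynaphthalen-1-ol
Product: 18 2-[(1R)-1-(tert-butyldimethylsilyloxy)-4-methylpent-3-enyl]-5,8-dimethoxynaphthalene-1,4-dione
Conditions: (KSO3)2NO (3 equiv), KH2PO4 buffer (pH 6), acetone/H2O, 0 °C → rt
Reagents that add atoms: Fremy's salt (KSO3)2NO, [K+].[K+].[O]N(S(=O)(=O)[O-])S(=O)(=O)[O-] (supplies the C4 oxygen)
Why: Teuber oxidation, in which the nitroxyl radical forms the naphthoxyl radical, a second equivalent adds at the unsubstituted para carbon C4 (C2 is blocked) and loss of imidodisulfonate gives the 1,4-quinone under near-neutral conditions that should leave the silyl ether, the alkene and the dimethoxy ring untouched.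

Step 11
Reactants: 18 2-[(1R)-1-(tert-butyldimethylsilyloxy)-4-methylpent-3-enyl]-5,8-dimethoxynaphthalene-1,4-dione
Product: 19 2-[(1R)-1-(tert-butyldimethylsilyloxy)-4-methylpent-3-enyl]-5,8-dihydroxynaphthalene-1,4-dione
Conditions: BCl3 (4 equiv, 1 M in CH2Cl2), CH2Cl2, –78 → –30 °C; cold aq NaHCO3
Reagents that add atoms: none
Why: Chelation-assisted Lewis acid ether cleavage: each methoxy group is peri to a quinone carbonyl, so BCl3 binds in a six-membered chelate and chloride removes the methyl group at low temperature, while the silyl ether kept on C1' prevents the hydroxyl from adding to the prenyl alkene (cycloshikonin formation).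

Step 12
Reactants: 19 2-[(1R)-1-(tert-butyldimethylsilyloxy)-4-methylpent-3-enyl]-5,8-dihydroxynaphthalene-1,4-dione
Product: 20 shikonin, 5,8-dihydroxy-2-[(1R)-1-hydroxy-4-methylpent-3-enyl]naphthalene-1,4-dione
Conditions: HF·pyridine, pyridine/THF, 0 °C → rt
Reagents that add atoms: none
Why: Fluoride-mediated Si–O cleavage under buffered, mildly acidic conditions avoids basic fluoride sources that would deprotonate and degrade the naphthazarin, and since no C–O bond at C1' is broken the configuration is kept.

Step 13
Reactants: 21 (2-carboxyethyl)triphenylphosphonium bromide; 22 methacrolein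
Product: 24 (3Z)-5-methylhexa-3,5-dienoic acid, via phosphonium ylide 23 (not isolated)
Conditions: NaHMDS (2.0 equiv), THF, –78 → –20 °C; then 22, –78 → 0 °C; acidify to pH 3 (1 M HCl); keep at or below rt and use promptly
Reagents that add atoms: none
Why: Wittig olefination with a non-stabilised ylide under lithium-free conditions goes through the kinetically favoured cis-oxaphosphetane and should give the Z alkene, the carboxylate form of the reagent suppresses retro-Michael loss of PPh3, and the product is kept cold because a cis-dienyl CH2 can undergo a [1,5]-hydrogen shift into conjugation on heating.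

Step 14
Reactants: 20 shikonin; 24 (3Z)-5-methylhexa-3,5-dienoic acid
Product: 26 (1R)-1-(5,8-dihydroxy-1,4-dioxo-1,4-dihydronaphthalen-2-yl)-4-methylpent-3-enyl (3Z)-5-methylhexa-3,5-dienoate, via O-acylisourea 25 (not isolated)
Conditions: 24 (1.5 equiv), DCC (1.5 equiv), DMAP (0.1 equiv), CH2Cl2, –10 → 0 °C
Reagents that add atoms: none
Why: Steglich esterification acylates the side-chain secondary alcohol while the two peri hydroxyls, tied up in hydrogen bonds to the quinone carbonyls, stay free, the C1'–O bond is not broken (retention), and low temperature with only catalytic DMAP should keep the skipped Z diene from moving into conjugation with the ester carbonyl.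

**Compound list**
1 | 2-bromo-1,4-dimethoxybenzene | COc1ccc(OC)c(Br)c1 | starting material
2 | methoxyallene (1-methoxypropa-1,2-diene) | C=C=COC | starting material
3 | (2,5-dimethoxyphenyl)magnesium bromide (formed in the flask) | COc1ccc(OC)c([Mg]Br)c1 | intermediate
4 | 3-(2,5-dimethoxyphenyl)prop-1-yne | COc1ccc(OC)c(CC#C)c1 | intermediate
5 | 4-methylpent-3-enoic acid | CC(C)=CCC(=O)O | starting material
6 | 1-(4-methylpent-3-enoyl)imidazole (formed in the flask) | CC(C)=CCC(=O)n1ccnc1 | intermediate
7 | N-methoxy-N,4-dimethylpent-3-enamide | CC(C)=CCC(=O)N(C)OC | intermediate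
8 | lithium 3-(2,5-dimethoxyphenyl)prop-1-yn-1-ide (formed in the flask) | COc1ccc(OC)c(CC#C[Li])c1 | intermediate
9 | 1-(2,5-dimethoxyphenyl)-7-methyloct-6-en-2-yn-4-one | COc1ccc(OC)c(CC#CC(=O)CC=C(C)C)c1 | intermediate
10 | (4R)-1-(2,5-dimethoxyphenyl)-7-methyloct-6-en-2-yn-4-ol | COc1ccc(OC)c(CC#C[C@H](O)CC=C(C)C)c1 | intermediate
11 | (2Z,4R)-1-(2,5-dimethoxyphenyl)-7-methyl-3-(tributylstannyl)octa-2,6-dien-4-ol | COc1ccc(OC)c(C/C=C(\[Sn](CCCC)(CCCC)CCCC)[C@H](O)CC=C(C)C)c1 | intermediate
12 | tert-butyl{[(2Z,4R)-1-(2,5-dimethoxyphenyl)-7-methyl-3-(tributylstannyl)octa-2,6-dien-4-yl]oxy}dimethylsilane | COc1ccc(OC)c(C/C=C(\[Sn](CCCC)(CCCC)CCCC)[C@H](O[Si](C)(C)C(C)(C)C)CC=C(C)C)c1 | intermediate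
13 | tert-butyl{[(2Z,4R)-1-(2,5-dimethoxyphenyl)-3-iodo-7-methylocta-2,6-dien-4-yl]oxy}dimethylsilane | COc1ccc(OC)c(C/C=C(\I)[C@H](O[Si](C)(C)C(C)(C)C)CC=C(C)C)c1 | intermediate
14 | (Z)-2-[(1R)-1-(tert-butyldimethylsilyloxy)-4-methylpent-3-enyl]-4-(2,5-dimethoxyphenyl)but-2-enoic acid | COc1ccc(OC)c(C/C=C(\C(=O)O)[C@H](O[Si](C)(C)C(C)(C)C)CC=C(C)C)c1 | intermediate
15 | mixed trifluoroacetic anhydride of acid 14 (formed in the flask) | COc1ccc(OC)c(C/C=C(\C(=O)OC(=O)C(F)(F)F)[C@H](O[Si](C)(C)C(C)(C)C)CC=C(C)C)c1 | intermediate
16 | 2-[(1R)-1-(tert-butyldimethylsilyloxy)-4-methylpent-3-enyl]-5,8-dimethoxy-4H-naphthalen-1-one (formed in the flask) | COc1ccc(OC)c2c1CC=C([C@H](O[Si](C)(C)C(C)(C)C)CC=C(C)C)C2=O | intermediate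
17 | 2-[(1R)-1-(tert-butyldimethylsilyloxy)-4-methylpent-3-enyl]-5,8-dimethoxynaphthalen-1-ol | COc1ccc(OC)c2c(O)c([C@H](O[Si](C)(C)C(C)(C)C)CC=C(C)C)ccc12 | intermediate
18 | 2-[(1R)-1-(tert-butyldimethylsilyloxy)-4-methylpent-3-enyl]-5,8-dimethoxynaphthalene-1,4-dione | COc1ccc(OC)c2c1C(=O)C=C([C@H](O[Si](C)(C)C(C)(C)C)CC=C(C)C)C2=O | intermediate
19 | 2-[(1R)-1-(tert-butyldimethylsilyloxy)-4-methylpent-3-enyl]-5,8-dihydroxynaphthalene-1,4-dione | O=C1C=C([C@H](O[Si](C)(C)C(C)(C)C)CC=C(C)C)C(=O)c2c(O)ccc(O)c12 | intermediate
20 | shikonin, 5,8-dihydroxy-2-[(1R)-1-hydroxy-4-methylpent-3-enyl]naphthalene-1,4-dione | O=C1C=C([C@H](O)CC=C(C)C)C(=O)c2c(O)ccc(O)c12 | intermediate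
21 | (2-carboxyethyl)triphenylphosphonium bromide | OC(=O)CC[P+](c1ccccc1)(c1ccccc1)c1ccccc1.[Br-] | starting material
22 | methacrolein (2-methylprop-2-enal) | CC(=C)C=O | starting material
23 | sodium 3-(triphenylphosphoranylidene)propanoate (formed in the flask) | [Na+].[O-]C(=O)CC=P(c1ccccc1)(c1ccccc1)c1ccccc1 | intermediate
24 | (3Z)-5-methylhexa-3,5-dienoic acid | C=C(C)/C=C\CC(=O)O | intermediate
25 | O-[(3Z)-5-methylhexa-3,5-dienoyl]-N,N'-dicyclohexylisourea (formed in the flask) | C=C(C)/C=C\CC(=O)OC(=NC1CCCCC1)NC1CCCCC1 | intermediate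
26 | (1R)-1-(5,8-dihydroxy-1,4-dioxo-1,4-dihydronaphthalen-2-yl)-4-methylpent-3-enyl (3Z)-5-methylhexa-3,5-dienoate | C=C(C)/C=C\CC(=O)O[C@H](CC=C(C)C)C1=CC(=O)c2c(O)ccc(O)c2C1=O | target

**Step count**
Total: 14 steps. Longest linear sequence: 12 steps (1, 3, 4, 5, 6, 7, 8, 9, 10, 11, 12, 14) from 2-bromo-1,4-dimethoxybenzene.

**Steps most likely to fail**

Step 9 (ring closure). The buffered mixed anhydride may be too weak an electrophile. Z to E isomerisation of the activated enoate, acylation by the side-chain alkene, or acid-induced loss of the silyl ether once the buffer is relaxed could then overtake attack by the arene. The fallback sets out from 14 and uses the thermal, basic variant of the same ring closure: acetic anhydride and anhydrous NaOAc at about 120 °C. This works through the mixed acetic anhydride, reversible vinylketene formation and 6π electrocyclisation, so it does not depend on keeping the Z geometry and never becomes strongly acidic. It would give 2-[(1R)-1-(tert-butyldimethylsilyloxy)-4-methylpent-3-enyl]-5,8-dimethoxynaphthalen-1-yl acetate F1. Methanolysis of F1 (K2CO3, MeOH, 0 °C, under argon) comes back to the route at 17.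

Step 11 (demethylation). The Lewis acid may cleave or ionise the C1' silyl ether, after which the freed hydroxyl adds to the prenyl alkene, or the second methyl ether may be cleaved incompletely. The fallback sets out from 18 and removes the methyl groups oxidatively instead. Brief treatment with AgO and 6 M HNO3 in dioxane at rt would give 2-[(1R)-1-(tert-butyldimethylsilyloxy)-4-methylpent-3-enyl]naphthalene-1,4,5,8-tetrone F2. Immediate reduction of F2 with aqueous Na2S2O4 comes back to the route at 19.

Step 3 (ynone formation). The arylmethyl-substituted ynone 9 may isomerise to an allenyl ketone through its acidic propargylic, benzylic CH2 group, during isolation or in step 4. The fallback sets out from 7 and attaches the arylmethyl group only after the stereocentre is in place: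
- Lithiated ethynyltrimethylsilane (n-BuLi, THF, –78 °C) added to 7 would give 6-methyl-1-(trimethylsilyl)hept-5-en-1-yn-3-one F3, which has no arylmethyl group.
- The transfer hydrogenation of step 4 with the same catalyst would give (3R)-6-methyl-1-(trimethylsilyl)hept-5-en-1-yn-3-ol F4.
- K2CO3 in MeOH would give (3R)-6-methylhept-5-en-1-yn-3-ol F5.
- Double deprotonation of F5 with EtMgBr (2.1 equiv, THF) and CuBr-catalysed coupling of the alkynylmagnesium alkoxide with purchased 2,5-dimethoxybenzyl bromide comes back to the route at 10.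

**Further compounds**
F1 | step 9 | 2-[(1R)-1-(tert-butyldimethylsilyloxy)-4-methylpent-3-enyl]-5,8-dimethoxynaphthalen-1-yl acetate | COc1ccc(OC)c2c(OC(C)=O)c([C@H](O[Si](C)(C)C(C)(C)C)CC=C(C)C)ccc12
F2 | step 11 | 2-[(1R)-1-(tert-butyldimethylsilyloxy)-4-methylpent-3-enyl]naphthalene-1,4,5,8-tetrone | O=C1C=CC(=O)C2=C1C(=O)C=C([C@H](O[Si](C)(C)C(C)(C)C)CC=C(C)C)C2=O
F3 | step 3 | 6-methyl-1-(trimethylsilyl)hept-5-en-1-yn-3-one | CC(C)=CCC(=O)C#C[Si](C)(C)C
F4 | step 3 | (3R)-6-methyl-1-(trimethylsilyl)hept-5-en-1-yn-3-ol | C[Si](C)(C)C#C[C@H](O)CC=C(C)C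
F5 | step 3 | (3R)-6-methylhept-5-en-1-yn-3-ol | C#C[C@H](O)CC=C(C)C
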